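## Structural features

The target is a 2,3,4-trisubstituted tetrahydrofuran (ring A: O1, C2, C3, C4, C5) of the 7,9'-epoxylignan type. In lignan numbering C2 = C7 (guaiacyl-bearing), C3 = C8 (bearing C9H2O), C4 = C8' (bearing the carbinol C7') and C5 = C9'. O9 carries an (E)-p-coumaroyl ester, C7' carries a free secondary benzylic hydroxyl and the second guaiacyl group, and three phenols are free. Four contiguous stereocentres, C7(S)–C8(R)–C8'(R)–C7'(S), run through the molecule; on ring A the C2 aryl group is trans to C3–C9, while C3–C9 and C4–C7' are cis. The array is hidden-C2-symmetric: two ArCH(O)–CH(CH2O)– halves of identical configuration are joined at C8–C8', and only the use of the four oxygens (O7 etherified to C9', O9 acylated, O7' free) breaks the symmetry. Fragile features are the two benzylic C–O bonds para to phenolic oxygen (ionisation, epimerisation, hydrogenolysis), the cinnamate ester (base, hydride, ozone, hydrogenation) and the electron-rich arenes. The real difficulty is the C8–C8' bond with its two stereocentres, their relation to both benzylic carbinols, the thermodynamically disfavoured 3,4-cis arrangement, and the unsymmetrical use of two constitutionally equivalent halves. The key step exploits the C7–C8–C8'–C7' tetrad: one benzylic carbinol configuration, taken three times from a single alcohol, is kept at C7 and C7' and relayed by a [3,3] shift into C8 and C8'. Below, Ar denotes 3-methoxy-4-(triisopropylsilyloxy)phenyl.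

## Logic of the disconnections

In one sentence: an Ireland–Claisen rearrangement of 12 forms C8–C8' and both central stereocentres.

26 is cut at its three phenolic O–H bonds (back to 25) and at the acyl–O9 bond (back to 21 and 24). The cinnamate and the free phenols are the most fragile groups and are therefore introduced last. The gain is that 21 is the complete core with all four stereocentres. The demand is an acylation that tells primary O9–H from secondary benzylic O7'–H, and a final deprotection that is neither acidic nor reductive.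

21 is traced to 20 by re-forming the C9(=O)–O7' lactone bond. The cis-fused bicyclic lactone holds the 3,4-cis relation and ties up O7' and C9 together, so O7' is distinguished from O7 and C9 from C9' without protecting groups. The forward step must be a hydride reduction that spares the aryl silyl ethers.

20 is cut at the O7–C9' bond of ring A and goes back through 19 to 16, in which C9' is the inner carbon of an (E)-styryl group. Ring A then closes by itself once C9' is an aldehyde, and no free primary alcohol is ever placed next to the lactone. The gain is a monocyclic γ,δ-unsaturated acid derivative, which is the retron of a [3,3] shift. The demands are alkene cleavage in the presence of electron-rich arenes, and removal of the hemiacetal hydroxyl without ionising the benzylic C7–O bond.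

16 is cut at C8–C8' (and at the C9–O7' lactone bond, which forms in the work-up), giving ester 12. Both central stereocentres arise in one step from an allylic C–O stereocentre, and the two termini emerge already differentiated (C9 carboxyl, C9' alkene). The forward step needs a (Z)-silyl ketene acetal, a chair transition state, and silylation of the enolate before it can lose the β-silyloxy group.

12 is cut at the ester C–O bond into 6 and 11. Because the two hydroxyls of 6 are homotopic, only mono- versus diacylation has to be controlled.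

6 is cut at its C=C bond into two molecules of 5. 11 goes back through 9 and 7 to 5 by changing the terminal alkene into a carboxyl group. 5 comes from racemic 4 by enzymatic resolution, 4 from 2 and 3 by C7–C8 bond formation, and 2 from 1. 24 comes from 22. All three benzylic stereocentres thus derive from one resolved alcohol.

## Other disconnections considered

Alternative 1: This is the first disconnection that comes to mind: cut O7–C9' (cycloetherification) and C7–C8 (aldol). In the forward sense the lithium enolate of lactone A1 would add to aldehyde 2 trans to the C8' substituent to give A2, followed by hydride reduction and closure of O7 onto C9'. The enolate aldol controls C8 but gives no reliable control of the new C7 carbinol (open transition state). A1 needs its own stereocontrolled synthesis. After reduction, C9–OH and C9'–OH are both primary and need extra protecting-group steps to be told apart. The chosen plan sets C8 and C8' together with C7 and C7' already fixed, and differentiates C9 from C9' in the same step.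

Alternative 2: Cut C8–C8' symmetrically: oxidative homocoupling of the dianion of hydroxy ester A3 to the C2-symmetric succinate A4. A chelated β-alkoxide enolate reacts anti to its β-substituent (as in the Frater–Seebach alkylation), so the coupling should give the 7,8-anti/7',8'-anti isomer A4, not the 7,8-syn array of the target. Any C2-symmetric coupling product also has homotopic C9/C9' and O7/O7' termini, so the ether/ester pattern would need a statistical monofunctionalisation late in the route. The chosen plan keeps the symmetry idea but delivers the termini differentiated.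

Alternative 3: Cut C7–C8 and C8'–C9' together: a (3+2) cycloaddition of the 1,3-dipole released by fluoride from A6 onto butenolide A5 would give 20 in one step. Addition anti to the C7' aryl group is secure. The regiochemistry of a non-stabilised dipole with an unsymmetrical acceptor and the exo/endo position of the C7 aryl group have no controlling element in either partner. The acidic γ-hydrogen of A5 also invites racemisation under basic fluoride. The route would be shorter but three of the four stereochemical questions would be left open.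

Key step: step 9

Step 1
Reactants: 1 vanillin (4-hydroxy-3-methoxybenzaldehyde)
Product: 2 3-methoxy-4-(triisopropylsilyloxy)benzaldehyde
Conditions: iPr3SiCl (1.1 equiv), imidazole (2 equiv), DMF, 23 °C
Reagents that add atoms: chlorotri(propan-2-yl)silane, CC(C)[Si](Cl)(C(C)C)C(C)C
Why: Phenol silylation; the bulky aryl silyl ether tolerates Grignard, amide base, hydride and ozone and is removed by fluoride at the end.

Step 2
Reactants: 2 3-methoxy-4-(triisopropylsilyloxy)benzaldehyde; 3 vinylmagnesium bromide (CH2=CHMgBr)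
Product: 4 rac-1-Ar-prop-2-en-1-ol
Conditions: CH2=CHMgBr (1.2 equiv), THF, −78 → 0 °C; aq. NH4Cl
Reagents that add atoms: none
Why: Grignard 1,2-addition to an aromatic aldehyde forms the C7–C8 bond of each half; the product is racemic.

Step 3
Reactants: 4 rac-1-Ar-prop-2-en-1-ol
Product: 5 (1S)-1-Ar-prop-2-en-1-ol
Conditions: Novozym 435 (immobilised Candida antarctica lipase B), vinyl acetate (3 equiv), tert-butyl methyl ether, 30 °C, to just past half conversion
Reagents that add atoms: none
Why: Lipase-catalysed kinetic resolution by irreversible transesterification; with aryl as the large and vinyl as the medium substituent the enzyme should acylate the (R)-alcohol, so the unreacted (S)-alcohol is recovered and separated from the acetate.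

Step 4
Reactants: 5 (1S)-1-Ar-prop-2-en-1-ol (two equivalents)
Product: 6 (1S,2E,4S)-1,4-bis(Ar)but-2-ene-1,4-diol
Conditions: RuCl2(=CHPh)(PCy3)(H2IMes) (second-generation Grubbs catalyst, 5 mol %), 1,4-benzoquinone (10 mol %), CH2Cl2 (0.5 M), 40 °C, argon sweep
Reagents that add atoms: none
Why: Olefin self-metathesis of a secondary allylic alcohol, driven by loss of ethene and expected to give the thermodynamically favoured (E)-alkene; the carbinol centres are untouched, so the product is C2-symmetric, and any residual (R)-alcohol ends up in a separable meso diol; benzoquinone suppresses ruthenium hydride isomerisation.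

Step 5
Reactants: 5 (1S)-1-Ar-prop-2-en-1-ol
Product: 7 triethyl{[(1S)-1-Ar-prop-2-en-1-yl]oxy}silane
Conditions: Et3SiCl (1.2 equiv), imidazole (2 equiv), CH2Cl2, 0 °C
Reagents that add atoms: chlorotriethylsilane, CC[Si](Cl)(CC)CC
Why: Silylation of the secondary alcohol; the triethylsilyl ether survives hydroboration, oxidation and amide base and is later cleaved by dilute acetic acid without touching the aryl silyl ethers.

Step 6
Reactants: 7 triethyl{[(1S)-1-Ar-prop-2-en-1-yl]oxy}silane
Product: 9 (3S)-3-Ar-3-(triethylsilyloxy)propan-1-ol, via alkylborane 8 (not isolated)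
Conditions: 9-borabicyclo[3.3.1]nonane (1.5 equiv), THF, 0 → 23 °C; then 30% H2O2, aq. NaOAc, 0 → 23 °C
Reagents that add atoms: hydrogen peroxide, OO
Why: Anti-Markovnikov hydroboration–oxidation of a terminal alkene; the bulky borane adds only at the CH2 terminus and the buffered oxidation spares both silyl ethers; the stereocentre is not involved.

Step 7
Reactants: 9 (3S)-3-Ar-3-(triethylsilyloxy)propan-1-ol
Product: 11 (3S)-3-Ar-3-(triethylsilyloxy)propanoic acid, via aldehyde 10 (not isolated)
Conditions: TEMPO (0.2 equiv), PhI(OAc)2 (2.5 equiv), MeCN/aq. pH 7 phosphate buffer 1:1, 23 °C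
Reagents that add atoms: water, O
Why: Oxoammonium-mediated oxidation of a primary alcohol through the aldehyde hydrate to the acid; the buffered, non-basic medium avoids β-elimination of the silyloxy group and loss of the silyl ethers.

Step 8
Reactants: 6 (1S,2E,4S)-1,4-bis(Ar)but-2-ene-1,4-diol; 11 (3S)-3-Ar-3-(triethylsilyloxy)propanoic acid
Product: 12 (1S,2E,4S)-4-hydroxy-1,4-bis(Ar)but-2-en-1-yl (3S)-3-Ar-3-(triethylsilyloxy)propanoate
Conditions: 6 (2.5 equiv, excess recovered), DCC (1.1 equiv), DMAP (0.1 equiv), CH2Cl2, 0 → 23 °C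
Reagents that add atoms: none
Why: Steglich esterification; the two hydroxyls of the C2-symmetric diol are homotopic, so either gives the same monoester and the excess of diol suppresses diacylation; the neutral conditions avoid ionisation of the benzylic allylic C–O bond.

Step 9
Reactants: 12 (1S,2E,4S)-4-hydroxy-1,4-bis(Ar)but-2-en-1-yl (3S)-3-Ar-3-(triethylsilyloxy)propanoate
Product: 16 (3S,4S,5S)-5-Ar-4-[(E)-2-Ar-ethenyl]-3-[(S)-Ar(hydroxy)methyl]dihydrofuran-2(3H)-one, via silyl ketene acetal 13 (not isolated), via trimethylsilyl ester 14 (not isolated), via dihydroxy acid 15 (not isolated)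
Conditions: LiN(iPr)2 (2.4 equiv) and Me3SiCl (4 equiv) premixed, THF/DMPU 4:1, −78 °C, then 23 °C; then AcOH/THF/H2O 3:1:1, 23 °C
Reagents that add atoms: none
Why: Ireland–Claisen rearrangement: deprotonation in THF/DMPU in the presence of Me3SiCl silylates O7' and traps the ester enolate as the (Z)-O-silyl ketene acetal 13 (C7 cis to OSiMe3) before it can expel the β-silyloxy group. On warming, 13 undergoes a concerted suprafacial [3,3] shift through a chair transition state with the aryl group on the allylic carbinol carbon equatorial, forming C8–C8' and the (E)-styrene of 14; the closest known reaction type is the ester enolate Claisen rearrangement of secondary (E)-allylic esters with 1,3-chirality transfer. C8' is set by the (S)-configured C–O stereocentre that is consumed (the new bond forms on the face from which oxygen departs), and C8 by the (Z)-geometry of the ketene acetal in the same chair, which places both CH(OSi)Ar groups equatorial and gives the syn C8/C8' relationship; C7 and C7' are carried unchanged from 11 and 6. The sigmatropic step closes no ring; in the acidic work-up the silyl ester and both alkyl silyl ethers are hydrolysed to 15 and O7'–H closes the γ-lactone on the C9 carboxyl (5-exo-trig), the only lactone possible without a four-membered ring, which distinguishes O7' from O7 and C9 from C9'. The step needs Z over E ketene acetal (DMPU), chair over boat (acyclic array), dominance of the in-ring stereocentre over the bias of the exocyclic C7 and C7' centres (the A(1,3)-minimised conformer of 13 should expose the face anti to the aryl group, which is the face used), and rearrangement faster than ionisation of the allylic ester (low temperature, basic medium).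

Step 10
Reactants: 16 (3S,4S,5S)-5-Ar-4-[(E)-2-Ar-ethenyl]-3-[(S)-Ar(hydroxy)methyl]dihydrofuran-2(3H)-one
Product: 19 (3S,3aS,6S,6aS)-3,6-bis(Ar)-4-hydroxytetrahydro-1H,3H-furo[3,4-c]furan-1-one (mixture at C4), via ozonide 17 (not isolated), via hydroxy aldehyde 18 (not isolated)
Conditions: O3, CH2Cl2, −78 °C (indicator dye end point); then PPh3 (1.5 equiv), −78 → 23 °C
Reagents that add atoms: ozone, [O-][O+]=O
Why: Ozonolysis with reductive work-up; the electron-rich styrene should react faster than the arenes, and the C9' aldehyde of 18 is captured at once by the cis-disposed O7–H as a five-membered hemiacetal (5-exo-trig), so ring A forms without a free primary alcohol next to the lactone; the excised carbon leaves as aldehyde 2, which can be reused.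

Step 11
Reactants: 19 (3S,3aS,6S,6aS)-3,6-bis(Ar)-4-hydroxytetrahydro-1H,3H-furo[3,4-c]furan-1-one
Product: 20 (3S,3aR,6S,6aS)-3,6-bis(Ar)tetrahydro-1H,3H-furo[3,4-c]furan-1-one
Conditions: Et3SiH (3 equiv), BF3·OEt2 (1.5 equiv), CH2Cl2, −78 → −40 °C
Reagents that add atoms: none
Why: Ionic hydrogenation of a lactol: the Lewis acid ionises the hemiacetal C9'–OH and the silane reduces the resulting oxocarbenium centre to CH2; no stereocentre is touched, the lactone is inert, and the low temperature should keep the benzylic C–O bonds from ionising.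

Step 12
Reactants: 20 (3S,3aR,6S,6aS)-3,6-bis(Ar)tetrahydro-1H,3H-furo[3,4-c]furan-1-one
Product: 21 {(2S,3R,4R)-2-Ar-4-[(S)-Ar(hydroxy)methyl]tetrahydrofuran-3-yl}methanol
Conditions: LiBH4 (2.5 equiv), THF, 0 → 23 °C; aq. NH4Cl
Reagents that add atoms: none
Why: Hydride reduction of the γ-lactone to the 1,4-diol releases primary O9–H and secondary benzylic O7'–H; the C7'–O bond is not broken, so its configuration is kept, and the aryl silyl ethers and ring A survive.

Step 13
Reactants: 22 p-coumaric acid [(E)-3-(4-hydroxyphenyl)prop-2-enoic acid]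
Product: 24 (E)-3-[4-(tert-butyldimethylsilyloxy)phenyl]prop-2-enoic acid, via silyl ester 23 (not isolated)
Conditions: tBuMe2SiCl (2.3 equiv), imidazole (4 equiv), DMF, 23 °C; then AcOH/THF/H2O, 23 °C
Reagents that add atoms: tert-butylchlorodimethylsilane, CC(C)(C)[Si](C)(C)Cl
Why: Bis-silylation followed by selective hydrolysis of the labile silyl ester leaves the aryl silyl ether, which blocks phenol acylation in the coupling.

Step 14
Reactants: 21 {(2S,3R,4R)-2-Ar-4-[(S)-Ar(hydroxy)methyl]tetrahydrofuran-3-yl}methanol; 24 (E)-3-[4-(tert-butyldimethylsilyloxy)phenyl]prop-2-enoic acid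
Product: 25 {(2S,3R,4R)-2-Ar-4-[(S)-Ar(hydroxy)methyl]tetrahydrofuran-3-yl}methyl (E)-3-[4-(tert-butyldimethylsilyloxy)phenyl]prop-2-enoate
Conditions: 24 (1.05 equiv), EDC·HCl (1.2 equiv), DMAP (0.1 equiv), CH2Cl2, −20 → 0 °C
Reagents that add atoms: none
Why: Carbodiimide (Steglich-type) esterification; the primary O9–H should be acylated in preference to the hindered secondary benzylic O7'–H at low temperature with near-stoichiometric acid; Mitsunobu activation is avoided because it would cyclise the 1,4-diol.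

Step 15
Reactants: 25 {(2S,3R,4R)-2-Ar-4-[(S)-Ar(hydroxy)methyl]tetrahydrofuran-3-yl}methyl (E)-3-[4-(tert-butyldimethylsilyloxy)phenyl]prop-2-enoate
Product: 26 {(2S,3R,4R)-4-[(S)-hydroxy(4-hydroxy-3-methoxyphenyl)methyl]-2-(4-hydroxy-3-methoxyphenyl)tetrahydrofuran-3-yl}methyl (E)-3-(4-hydroxyphenyl)prop-2-enoate (CNP0330050.2)
Conditions: Bu4NF (3.5 equiv), AcOH (4 equiv), THF, 0 °C
Reagents that add atoms: none
Why: Fluoride cleavage of the three aryl silyl ethers; acetic acid buffers the phenoxides so that the cinnamate is not transesterified, no acyl shift to O7' occurs, and no quinone methide forms at C7 or C7'.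

## Compound list

1 | vanillin (4-hydroxy-3-methoxybenzaldehyde) | COc1cc(C=O)ccc1O | starting material
2 | 3-methoxy-4-(triisopropylsilyloxy)benzaldehyde | COc1cc(C=O)ccc1O[Si](C(C)C)(C(C)C)C(C)C | intermediate
3 | vinylmagnesium bromide | C=C[Mg]Br | starting material
4 | rac-1-Ar-prop-2-en-1-ol | C=CC(O)c1ccc(O[Si](C(C)C)(C(C)C)C(C)C)c(OC)c1 | intermediate
5 | (1S)-1-Ar-prop-2-en-1-ol | C=C[C@H](O)c1ccc(O[Si](C(C)C)(C(C)C)C(C)C)c(OC)c1 | intermediate
6 | (1S,2E,4S)-1,4-bis(Ar)but-2-ene-1,4-diol | O[C@H](c1ccc(O[Si](C(C)C)(C(C)C)C(C)C)c(OC)c1)/C=C/[C@H](O)c1ccc(O[Si](C(C)C)(C(C)C)C(C)C)c(OC)c1 | intermediate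
7 | triethyl{[(1S)-1-Ar-prop-2-en-1-yl]oxy}silane | CC[Si](CC)(CC)O[C@@H](C=C)c1ccc(O[Si](C(C)C)(C(C)C)C(C)C)c(OC)c1 | intermediate
8 | 9-[(3S)-3-Ar-3-(triethylsilyloxy)propyl]-9-borabicyclo[3.3.1]nonane | CC[Si](CC)(CC)O[C@@H](CCB1C2CCCC1CCC2)c1ccc(O[Si](C(C)C)(C(C)C)C(C)C)c(OC)c1 | intermediate
9 | (3S)-3-Ar-3-(triethylsilyloxy)propan-1-ol | CC[Si](CC)(CC)O[C@@H](CCO)c1ccc(O[Si](C(C)C)(C(C)C)C(C)C)c(OC)c1 | intermediate
10 | (3S)-3-Ar-3-(triethylsilyloxy)propanal | CC[Si](CC)(CC)O[C@@H](CC=O)c1ccc(O[Si](C(C)C)(C(C)C)C(C)C)c(OC)c1 | intermediate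
11 | (3S)-3-Ar-3-(triethylsilyloxy)propanoic acid | CC[Si](CC)(CC)O[C@@H](CC(=O)O)c1ccc(O[Si](C(C)C)(C(C)C)C(C)C)c(OC)c1 | intermediate
12 | (1S,2E,4S)-4-hydroxy-1,4-bis(Ar)but-2-en-1-yl (3S)-3-Ar-3-(triethylsilyloxy)propanoate | CC[Si](CC)(CC)O[C@@H](CC(=O)O[C@H](c1ccc(O[Si](C(C)C)(C(C)C)C(C)C)c(OC)c1)/C=C/[C@H](O)c1ccc(O[Si](C(C)C)(C(C)C)C(C)C)c(OC)c1)c1ccc(O[Si](C(C)C)(C(C)C)C(C)C)c(OC)c1 | intermediate
13 | {[(1Z,3S)-3-Ar-1-{[(1S,2E,4S)-1,4-bis(Ar)-4-(trimethylsilyloxy)but-2-en-1-yl]oxy}-3-(triethylsilyloxy)prop-1-en-1-yl]oxy}trimethylsilane | C[Si](C)(C)O/C(=C\[C@H](O[Si](CC)(CC)CC)c1ccc(O[Si](C(C)C)(C(C)C)C(C)C)c(OC)c1)O[C@H](c1ccc(O[Si](C(C)C)(C(C)C)C(C)C)c(OC)c1)/C=C/[C@H](O[Si](C)(C)C)c1ccc(O[Si](C(C)C)(C(C)C)C(C)C)c(OC)c1 | intermediate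
14 | trimethylsilyl (2S,3S,4E)-5-Ar-2-[(S)-Ar(triethylsilyloxy)methyl]-3-[(S)-Ar(trimethylsilyloxy)methyl]pent-4-enoate | C[Si](C)(C)OC(=O)[C@H]([C@H](O[Si](CC)(CC)CC)c1ccc(O[Si](C(C)C)(C(C)C)C(C)C)c(OC)c1)[C@H](/C=C/c1ccc(O[Si](C(C)C)(C(C)C)C(C)C)c(OC)c1)[C@H](O[Si](C)(C)C)c1ccc(O[Si](C(C)C)(C(C)C)C(C)C)c(OC)c1 | intermediate
15 | (2S,3S,4E)-5-Ar-2,3-bis[(S)-Ar(hydroxy)methyl]pent-4-enoic acid | OC(=O)[C@H]([C@H](O)c1ccc(O[Si](C(C)C)(C(C)C)C(C)C)c(OC)c1)[C@H](/C=C/c1ccc(O[Si](C(C)C)(C(C)C)C(C)C)c(OC)c1)[C@H](O)c1ccc(O[Si](C(C)C)(C(C)C)C(C)C)c(OC)c1 | intermediate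
16 | (3S,4S,5S)-5-Ar-4-[(E)-2-Ar-ethenyl]-3-[(S)-Ar(hydroxy)methyl]dihydrofuran-2(3H)-one | O=C1O[C@H](c2ccc(O[Si](C(C)C)(C(C)C)C(C)C)c(OC)c2)[C@@H](/C=C/c2ccc(O[Si](C(C)C)(C(C)C)C(C)C)c(OC)c2)[C@H]1[C@H](O)c1ccc(O[Si](C(C)C)(C(C)C)C(C)C)c(OC)c1 | intermediate
17 | (3S,4S,5S)-5-Ar-3-[(S)-Ar(hydroxy)methyl]-4-(5-Ar-1,2,4-trioxolan-3-yl)dihydrofuran-2(3H)-one (trioxolane stereoisomers) | O=C1O[C@H](c2ccc(O[Si](C(C)C)(C(C)C)C(C)C)c(OC)c2)[C@@H](C2OOC(c3ccc(O[Si](C(C)C)(C(C)C)C(C)C)c(OC)c3)O2)[C@H]1[C@H](O)c1ccc(O[Si](C(C)C)(C(C)C)C(C)C)c(OC)c1 | intermediate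
18 | (2S,3S,4S)-2-Ar-4-[(S)-Ar(hydroxy)methyl]-5-oxotetrahydrofuran-3-carbaldehyde | O=C1O[C@H](c2ccc(O[Si](C(C)C)(C(C)C)C(C)C)c(OC)c2)[C@@H](C=O)[C@H]1[C@H](O)c1ccc(O[Si](C(C)C)(C(C)C)C(C)C)c(OC)c1 | intermediate
19 | (3S,3aS,6S,6aS)-3,6-bis(Ar)-4-hydroxytetrahydro-1H,3H-furo[3,4-c]furan-1-one (mixture at C4) | O=C1O[C@H](c3ccc(O[Si](C(C)C)(C(C)C)C(C)C)c(OC)c3)[C@H]2C(O)O[C@H](c3ccc(O[Si](C(C)C)(C(C)C)C(C)C)c(OC)c3)[C@@H]12 | intermediate
20 | (3S,3aR,6S,6aS)-3,6-bis(Ar)tetrahydro-1H,3H-furo[3,4-c]furan-1-one | O=C1O[C@H](c3ccc(O[Si](C(C)C)(C(C)C)C(C)C)c(OC)c3)[C@H]2CO[C@H](c3ccc(O[Si](C(C)C)(C(C)C)C(C)C)c(OC)c3)[C@@H]12 | intermediate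
21 | {(2S,3R,4R)-2-Ar-4-[(S)-Ar(hydroxy)methyl]tetrahydrofuran-3-yl}methanol | COc1cc([C@@H](O)[C@H]2CO[C@H](c3ccc(O[Si](C(C)C)(C(C)C)C(C)C)c(OC)c3)[C@H]2CO)ccc1O[Si](C(C)C)(C(C)C)C(C)C | intermediate
22 | p-coumaric acid [(E)-3-(4-hydroxyphenyl)prop-2-enoic acid] | OC(=O)/C=C/c1ccc(O)cc1 | starting material
23 | tert-butyldimethylsilyl (E)-3-[4-(tert-butyldimethylsilyloxy)phenyl]prop-2-enoate | CC(C)(C)[Si](C)(C)OC(=O)/C=C/c1ccc(O[Si](C)(C)C(C)(C)C)cc1 | intermediate
24 | (E)-3-[4-(tert-butyldimethylsilyloxy)phenyl]prop-2-enoic acid | OC(=O)/C=C/c1ccc(O[Si](C)(C)C(C)(C)C)cc1 | intermediate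
25 | {(2S,3R,4R)-2-Ar-4-[(S)-Ar(hydroxy)methyl]tetrahydrofuran-3-yl}methyl (E)-3-[4-(tert-butyldimethylsilyloxy)phenyl]prop-2-enoate | COc1cc([C@@H](O)[C@H]2CO[C@H](c3ccc(O[Si](C(C)C)(C(C)C)C(C)C)c(OC)c3)[C@H]2COC(=O)/C=C/c2ccc(O[Si](C)(C)C(C)(C)C)cc2)ccc1O[Si](C(C)C)(C(C)C)C(C)C | intermediate
26 | {(2S,3R,4R)-4-[(S)-hydroxy(4-hydroxy-3-methoxyphenyl)methyl]-2-(4-hydroxy-3-methoxyphenyl)tetrahydrofuran-3-yl}methyl (E)-3-(4-hydroxyphenyl)prop-2-enoate | COc1cc([C@@H](O)[C@H]2CO[C@H](c3ccc(O)c(OC)c3)[C@H]2COC(=O)/C=C/c2ccc(O)cc2)ccc1O | target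

## Step count and least certain steps

Total step count: 15. Longest linear sequence: 13 steps (steps 1, 2, 3, 5, 6, 7, 8, 9, 10, 11, 12, 14, 15).

**Step 9 (key step).** The most likely failures are:
- β-elimination of triethylsilanolate from the ester enolate before it is silylated, because DMPU makes the enolate more reactive;
- incomplete Z-selectivity in ketene acetal formation, which would give the C8 epimer;
- erosion of facial control if the exocyclic C7 and C7' centres oppose the chair-imposed sense.

The fallback sets out from 6 and returns at 20, so it needs neither an ester enolate nor 11. Johnson–Claisen rearrangement of 6 with MeC(OEt)3 and catalytic EtCO2H at 135 °C transfers the same carbinol chirality to C8', and lactonisation of the remaining hydroxyl gives the styryl lactone F1. Ozonolysis with NaBH4 work-up gives the hydroxymethyl lactone F2. Me3SiOTf/Et3N converts it to the bis-silyl ketene acetal F3. Aldehyde 2 with catalytic Me3SiOTf then forms an oxocarbenium ion on the side-chain oxygen, which the ketene acetal traps intramolecularly (Mukaiyama-type aldol cyclisation). This closes C7–C8 necessarily cis-fused, with the aryl group expected on the convex face, to give 20.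

**Step 4.** The most likely failure is ruthenium-hydride isomerisation of the allylic alcohol to the ethyl ketone, or sluggish dimerisation of a hindered secondary allylic alcohol. The fallback sets out from 2 and returns at 6. Double addition of BrMgC≡CMgBr to 2 gives the ynediol F4 as a stereoisomer mixture. MnO2 oxidises it to the ynedione F5. (R)-Alpine-Borane, with the alkynyl group acting as the small substituent, should give the (R,R)-ynediol F6. NaAlH2(OCH2CH2OMe)2 trans-reduces the propargylic diol to 6.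

**Step 8.** The most likely failure is diacylation, or loss of the monoester by ionisation and allylic transposition of the benzylic allylic ester during purification. The fallback sets out from 5 and 11 and returns at 12. Steglich esterification of 5 with 11 gives the allyl ester F7 with no statistical issue. Cross-metathesis of F7 with excess 5 (same ruthenium catalyst) then builds the (E)-alkene and the free carbinol terminus of 12 in one operation.

**Step 11.** The most likely failure is Lewis-acid ionisation of the benzylic C7–O bond, leading to epimerisation at C7 or reductive opening of ring A. The fallback sets out from 16 and returns at 20. Ozonolysis of 16 with NaBH4 work-up at −78 → 0 °C gives the diol lactone F8. TsCl in pyridine sulfonylates the primary hydroxyl selectively to the tosylate F9, which cyclises in the same flask by attack of O7 on C9' (5-exo-tet). The C7–O bond is never broken.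

## Further compounds

F1 | step 9 | (4R,5S)-5-Ar-4-[(E)-2-Ar-ethenyl]dihydrofuran-2(3H)-one | O=C1O[C@H](c2ccc(O[Si](C(C)C)(C(C)C)C(C)C)c(OC)c2)[C@@H](/C=C/c2ccc(O[Si](C(C)C)(C(C)C)C(C)C)c(OC)c2)C1
F2 | step 9 | (4R,5S)-5-Ar-4-(hydroxymethyl)dihydrofuran-2(3H)-one | O=C1O[C@H](c2ccc(O[Si](C(C)C)(C(C)C)C(C)C)c(OC)c2)[C@@H](CO)C1
F3 | step 9 | trimethyl({(4R,5S)-5-Ar-4-[(trimethylsilyloxy)methyl]-4,5-dihydrofuran-2-yl}oxy)silane | C[Si](C)(C)OC1=C[C@H](CO[Si](C)(C)C)[C@@H](c2ccc(O[Si](C(C)C)(C(C)C)C(C)C)c(OC)c2)O1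
F4 | step 4 | 1,4-bis(Ar)but-2-yne-1,4-diol (stereoisomer mixture) | OC(c1ccc(O[Si](C(C)C)(C(C)C)C(C)C)c(OC)c1)C#CC(O)c1ccc(O[Si](C(C)C)(C(C)C)C(C)C)c(OC)c1
F5 | step 4 | 1,4-bis(Ar)but-2-yne-1,4-dione | O=C(c1ccc(O[Si](C(C)C)(C(C)C)C(C)C)c(OC)c1)C#CC(=O)c1ccc(O[Si](C(C)C)(C(C)C)C(C)C)c(OC)c1
F6 | step 4 | (1R,4R)-1,4-bis(Ar)but-2-yne-1,4-diol | O[C@H](c1ccc(O[Si](C(C)C)(C(C)C)C(C)C)c(OC)c1)C#C[C@H](O)c1ccc(O[Si](C(C)C)(C(C)C)C(C)C)c(OC)c1
F7 | step 8 | (1S)-1-Ar-prop-2-en-1-yl (3S)-3-Ar-3-(triethylsilyloxy)propanoate | CC[Si](CC)(CC)O[C@@H](CC(=O)O[C@H](c1ccc(O[Si](C(C)C)(C(C)C)C(C)C)c(OC)c1)C=C)c1ccc(O[Si](C(C)C)(C(C)C)C(C)C)c(OC)c1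
F8 | step 11 | (3S,4R,5S)-5-Ar-3-[(S)-Ar(hydroxy)methyl]-4-(hydroxymethyl)dihydrofuran-2(3H)-one | O=C1O[C@H](c2ccc(O[Si](C(C)C)(C(C)C)C(C)C)c(OC)c2)[C@@H](CO)[C@H]1[C@H](O)c1ccc(O[Si](C(C)C)(C(C)C)C(C)C)c(OC)c1
F9 | step 11 | {(2S,3R,4S)-2-Ar-4-[(S)-Ar(hydroxy)methyl]-5-oxotetrahydrofuran-3-yl}methyl 4-methylbenzenesulfonate | O=C1O[C@H](c2ccc(O[Si](C(C)C)(C(C)C)C(C)C)c(OC)c2)[C@@H](COS(=O)(=O)c2ccc(C)cc2)[C@H]1[C@H](O)c1ccc(O[Si](C(C)C)(C(C)C)C(C)C)c(OC)c1
A1 | alternative 1 | (4R)-4-{(S)-Ar[(tert-butyldimethylsilyl)oxy]methyl}dihydrofuran-2(3H)-one | O=C1C[C@@H]([C@H](O[Si](C)(C)C(C)(C)C)c2ccc(O[Si](C(C)C)(C(C)C)C(C)C)c(OC)c2)CO1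
A2 | alternative 1 | (3S,4R)-3-[(S)-Ar(hydroxy)methyl]-4-{(S)-Ar[(tert-butyldimethylsilyl)oxy]methyl}dihydrofuran-2(3H)-one | O=C1[C@H]([C@H](O)c2ccc(O[Si](C(C)C)(C(C)C)C(C)C)c(OC)c2)[C@@H]([C@H](O[Si](C)(C)C(C)(C)C)c2ccc(O[Si](C(C)C)(C(C)C)C(C)C)c(OC)c2)CO1
A3 | alternative 2 | methyl (3S)-3-Ar-3-hydroxypropanoate | COC(=O)C[C@H](O)c1ccc(O[Si](C(C)C)(C(C)C)C(C)C)c(OC)c1
A4 | alternative 2 | dimethyl (2R,3R)-2,3-bis[(S)-Ar(hydroxy)methyl]butanedioate | COC(=O)[C@@H]([C@H](O)c1ccc(O[Si](C(C)C)(C(C)C)C(C)C)c(OC)c1)[C@H]([C@H](O)c1ccc(O[Si](C(C)C)(C(C)C)C(C)C)c(OC)c1)C(=O)OC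
A5 | alternative 3 | (5S)-5-Ar-furan-2(5H)-one | O=C1C=C[C@@H](c2ccc(O[Si](C(C)C)(C(C)C)C(C)C)c(OC)c2)O1
A6 | alternative 3 | {[chloro(Ar)methoxy]methyl}trimethylsilane | C[Si](C)(C)COC(Cl)c1ccc(O[Si](C(C)C)(C(C)C)C(C)C)c(OC)c1
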